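Numbering: ring A = C5–C6=C7(Ac)–C8(=O)–C9(OAng)–C10(OH); ring B = C10–C1–C2–C3(OAc)–C4(Me)–C5(Me). C9 and C10 are adjacent oxygenated carbons, and C10 is a tertiary carbinol at the ring fusion beside quaternary C5. This is a reduced acyloin, so C9–C10 can be formed from a C9 aldehyde acting as an acyl anion and the C10 ketone of ring B.
Cuts, in retrosynthetic order: C7–acetyl (Stille), the C9–O ester, the C8 ketone and C6=C7 alkene (traced back to a C9 ketone through a 7,8-epoxide and a 7-ene), C9–C10 (carbene-catalysed benzoin), C8–C9 (hydroformylation), C5–C6 (allylation), C5–CH3, C4–CH3.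
Forward: the six carbons of p-benzoquinone dimethyl monoketal become ring B. C4-Me, C5-Me and an allyl group are added, the C3 acetate is set, and CO supplies C9. Ring A then closes onto C10 in one step and is oxidised outward from C9.
Stereochemistry: C4 comes from a Cu/phosphoramidite-catalysed Me2Zn addition, C5 from alkylation anti to C4-Me, and C3 from hydride attack anti to both methyls. C10 is set by the C5 tether with a matched chiral carbene (cis fusion), and C9 by hydride delivery from the C10 hydroxyl.

Key step: step 8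

Conventions: C-numbers in the text are those of the plan, and locants inside systematic names belong to the name. β is the face of the bicycle that carries the C5 methyl group.
Assumption: the (S,R,R)-phosphoramidite is taken to give the (R)-adduct in step 1, by analogy with its sense of induction on cyclohex-2-enone; the mirror-image ligand serves if the sense is reversed.
Assumption: the (5aR,10bS)-triazolium salt is taken as the antipode matched to the substrate bias in step 8; the (5aS,10bR)-salt is the alternative.

Step 1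
Reactants: 1 4,4-dimethoxycyclohexa-2,5-dien-1-one
Product: 2 (R)-4,4-dimethoxy-5-methylcyclohex-2-en-1-one
Conditions: Me2Zn (1.3 equiv), Cu(OTf)2 (2 mol%), (S,R,R)-O,O′-(1,1′-binaphthyl-2,2′-diyl)-N,N-bis(1-phenylethyl)phosphoramidite (4 mol%), toluene, −25 °C; sat. aq. NH4Cl
Reagents that add atoms: dimethylzinc, C[Zn]C
Why: Copper-catalysed asymmetric conjugate addition of a dialkylzinc to a quinone monoketal is an established desymmetrisation in which the ligand selects one enantiotopic enone face and so sets C4, while the zinc dienolate formed shields the second enone from further addition.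

Step 2
Reactants: 2 (R)-4,4-dimethoxy-5-methylcyclohex-2-en-1-one
Product: 3 (5R,6R)-4,4-dimethoxy-5,6-dimethylcyclohex-2-en-1-one (trans; the 6-epimer serves equally)
Conditions: LiN(i-Pr)2 (1.05 equiv), THF, −78 °C; MeI, −78 → −20 °C
Reagents that add atoms: iodomethane, CI
Why: This is a kinetic α′-enolate alkylation of a cyclohexenone in which only C5 can be deprotonated, because the γ-carbon C3 is the ketal carbon; MeI should enter anti to the C4 methyl, and this centre is flattened again in step 3.

Step 3
Reactants: 3 (5R,6R)-4,4-dimethoxy-5,6-dimethylcyclohex-2-en-1-one; 4 allyl bromide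
Product: 5 (5R,6R)-6-allyl-4,4-dimethoxy-5,6-dimethylcyclohex-2-en-1-one (methyl groups cis)
Conditions: LiN(i-Pr)2 (1.1 equiv), THF, −78 → −20 °C; DMPU, 4 (1.5 equiv), −78 °C → rt
Reagents that add atoms: none
Why: In this second α′-alkylation, of the kind used on 6-methylcarvone-type enones, the C4 methyl of the cross-conjugated dienolate sits pseudo-axial to escape A(1,2) strain with the C5 methyl, so allyl bromide should bond to the opposite face and give quaternary C5 with the two methyl groups cis.

Step 4
Reactants: 5 (5R,6R)-6-allyl-4,4-dimethoxy-5,6-dimethylcyclohex-2-en-1-one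
Product: 7 (2R,3R)-2-allyl-2,3-dimethylcyclohexane-1,4-dione, via dimethylphenylsilyl enol ether 6 (not isolated)
Conditions: [(Ph3P)CuH]6 (5 mol% Cu), PhMe2SiH (1.5 equiv), toluene, rt; then 1 M HCl, THF, 0 °C
Reagents that add atoms: dimethylphenylsilane, C[SiH](C)c1ccccc1 (silicon stays only in 6); water, O (oxygen of the C3 ketone)
Why: Copper hydride-catalysed 1,4-hydrosilylation reduces only the conjugated C1=C2 bond and leaves the isolated allyl alkene, and the short cold acid quench cleaves the silyl enol ether and the now saturated, labile dimethyl ketal under conditions too mild to enolise the C3 ketone toward C4.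

Step 5
Reactants: 7 (2R,3R)-2-allyl-2,3-dimethylcyclohexane-1,4-dione
Product: 8 (2R,3R,4S)-2-allyl-4-hydroxy-2,3-dimethylcyclohexan-1-one
Conditions: LiBH(s-Bu)3 (1.0 equiv), THF, −78 °C; then aq. NaOH, H2O2, 0 °C
Reagents that add atoms: none
Why: The bulky trialkylborohydride should prefer the C3 ketone (α-CH) over the C10 ketone (α-quaternary) and attack it from the α-face along the equatorial path, anti to the C4 methyl and away from the syn-axial C5 methyl, giving the 3β-alcohol cis to C4-Me as in the reduction of 2-methylcyclohexanone to the cis-alcohol.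

Step 6
Reactants: 8 (2R,3R,4S)-2-allyl-4-hydroxy-2,3-dimethylcyclohexan-1-one
Product: 9 (1S,2R,3R)-3-allyl-2,3-dimethyl-4-oxocyclohexyl acetate
Conditions: Ac2O, DMAP (cat.), pyridine, CH2Cl2, rt
Reagents that add atoms: acetic anhydride, CC(=O)OC(C)=O
Why: DMAP-catalysed acylation installs the C3 acetate of the target, which then acts as its own protecting group because no later step uses strong base, hydroxide or an ester-reducing hydride.

Step 7
Reactants: 9 (1S,2R,3R)-3-allyl-2,3-dimethyl-4-oxocyclohexyl acetate
Product: 10 (1S,2R,3R)-2,3-dimethyl-4-oxo-3-(4-oxobutyl)cyclohexyl acetate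
Conditions: Rh(acac)(CO)2 (1 mol%), BIPHEPHOS (2 mol%), CO/H2 (1:1, 10 bar), toluene, 60 °C
Reagents that add atoms: carbon monoxide, [C-]#[O+]
Why: Linear-selective rhodium hydroformylation with a wide-bite-angle diphosphite adds C9 as the aldehyde at the terminal carbon, the neighbouring quaternary C5 further disfavours the branched isomer, and the neutral medium leaves the ketone and acetate untouched.

Step 8
Reactants: 10 (1S,2R,3R)-2,3-dimethyl-4-oxo-3-(4-oxobutyl)cyclohexyl acetate
Product: 11 3β-acetoxy-10β-hydroxy-4β,5β-dimethyl-cis-decalin-9-one [(1R,2S,4aR,8aR)-4a-hydroxy-1,8a-dimethyl-5-oxodecahydronaphthalen-2-yl acetate]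
Conditions: (5aR,10bS)-2-(pentafluorophenyl)-5a,10b-dihydro-4H,6H-indeno[2,1-b][1,2,4]triazolo[4,3-d][1,4]oxazin-2-ium tetrafluoroborate (15 mol%), NEt3 (15 mol%), toluene (0.05 M), 4 Å MS, Ar, rt → 40 °C
Reagents that add atoms: none
Why: NEt3 frees the carbene, which adds to the unhindered C9 aldehyde; proton transfer gives the nucleophilic enaminol, whose C9 attacks the C10 ketone, and collapse of the adduct expels the carbene to leave the C9 ketone beside the C10 carbinol. The closest known reaction type is the carbene-catalysed intramolecular crossed aldehyde–ketone benzoin cyclisation, which is documented for cyclic ketones bearing a 2-methyl-2-(ω-oxoalkyl) quaternary carbon next to the acceptor carbonyl. Ring A closes in the 6-exo-trig mode, with C9 bonding to C10 and the carbonyl oxygen staying outside the new ring. The new centre C10 is controlled by C5: the four-carbon tether lies equatorial on the α-face of ring B and reaches C10 best along the axial α-trajectory, which pushes the oxygen to the β-face, syn to the C5 methyl (cis-decalin), the triazolium antipode is chosen to reinforce this bias, and the reversibility of benzoin addition should also let the more stable cis-ketol accumulate. The step needs the aldehyde as donor and the ketone as acceptor without homo-benzoin or aldol reaction, which is secured by the carbene adding only to the aldehyde, by the intramolecular setting at moderate dilution and by the weak base, and the aldehyde has no α-leaving group that could divert the enaminol into redox esterification.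

Step 9
Reactants: 11 3β-acetoxy-10β-hydroxy-4β,5β-dimethyl-cis-decalin-9-one
Product: 12 3β-acetoxy-10β-hydroxy-4β,5β-dimethyl-cis-decal-7-en-9-one
Conditions: IBX (2 equiv), DMSO/fluorobenzene (1:2), 70 °C
Reagents that add atoms: none
Why: IBX dehydrogenation of a ketone proceeds through its enol, and since C10 is fully substituted only C8 can enolise, so a single C7=C8 enone should form while the tertiary alcohol and the acetate are inert.

Step 10
Reactants: 12 3β-acetoxy-10β-hydroxy-4β,5β-dimethyl-cis-decal-7-en-9-one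
Product: 13 3β-acetoxy-4β,5β-dimethyl-cis-decal-7-ene-9α,10β-diol
Conditions: Me4NBH(OAc)3 (4 equiv), MeCN/AcOH (1:1), −25 → 0 °C
Reagents that add atoms: none
Why: In this Saksena–Evans hydroxyl-directed reduction, acetate exchange binds boron to the 10β-hydroxyl and the hydride passes intramolecularly, in the 1,2-mode only, to the β-face of C9, which is also the open convex face because ring B shields the α-face, so the new hydroxyl should be 9α and trans to 10β-OH.

Step 11
Reactants: 13 3β-acetoxy-4β,5β-dimethyl-cis-decal-7-ene-9α,10β-diol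
Product: 14 3β-acetoxy-7α,8α-epoxy-4β,5β-dimethyl-cis-decalin-9α,10β-diol
Conditions: VO(acac)2 (5 mol%), t-BuOOH (decane, 1.5 equiv), CH2Cl2, 0 °C → rt
Reagents that add atoms: tert-butyl hydroperoxide, CC(C)(C)OO
Why: In this vanadium-catalysed hydroxyl-directed epoxidation the pseudo-axial secondary allylic 9α-hydroxyl binds the metal peroxide far better than the tertiary homoallylic 10β-hydroxyl and delivers oxygen syn, to the α-face; C7 and C8 later become sp2, so this face matters only in leaving the convex β-face open for step 12.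

Step 12
Reactants: 14 3β-acetoxy-7α,8α-epoxy-4β,5β-dimethyl-cis-decalin-9α,10β-diol
Product: 17 3β-acetoxy-4β,5β-dimethyl-cis-decal-6-ene-8α,9α,10β-triol, via hydroxy selenide 15 (not isolated), via selenoxide 16 (not isolated)
Conditions: (PhSe)2 (0.8 equiv), NaBH4 (1.7 equiv), EtOH, 0 °C → rt; AcOH (buffer), 14, 60 °C; then THF, 30% aq. H2O2, 0 °C → rt
Reagents that add atoms: diphenyl diselenide, c1ccc(cc1)[Se][Se]c1ccccc1 (selenium stays only in 15 and 16); hydrogen peroxide, OO (oxygen stays only in 16)
Why: In this organoselenium conversion of an epoxide into an allylic alcohol the soft selenolate enters from the convex β-face and opens the oxirane trans-diaxially (Fürst–Plattner rule) at C7, the carbon remote from the electron-withdrawing C9–O bond, much as steroidal 2α,3α-epoxides open at C2 beside an angular methyl; the selenoxide then undergoes syn-elimination away from the carbinol carbon toward C6–H, and the acetic acid buffer keeps the medium non-basic for the C3 acetate.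

Step 13
Reactants: 17 3β-acetoxy-4β,5β-dimethyl-cis-decal-6-ene-8α,9α,10β-triol
Product: 18 3β-acetoxy-9α,10β-dihydroxy-4β,5β-dimethyl-cis-decal-6-en-8-one
Conditions: activated MnO2 (20 equiv), CH2Cl2, rt
Reagents that add atoms: none
Why: MnO2 oxidation is selective for the allylic C8 hydroxyl over the saturated secondary C9 and tertiary C10 hydroxyls, which completes the shift of the carbonyl from C9 to C8 with the C6=C7 alkene already in conjugation.

Step 14
Reactants: 18 3β-acetoxy-9α,10β-dihydroxy-4β,5β-dimethyl-cis-decal-6-en-8-one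
Product: 19 3β-acetoxy-9α,10β-dihydroxy-7-iodo-4β,5β-dimethyl-cis-decal-6-en-8-one
Conditions: I2 (2 equiv), pyridine/CH2Cl2 (1:1), 0 °C → rt, dark
Reagents that add atoms: iodine, II
Why: α-Iodination of an enone by the Baylis–Hillman-type sequence of pyridine addition, iodination and elimination is known to work on 4,4-disubstituted cyclohexenones, and it is placed before the esterification so that iodine never meets the Z-configured angelate.

Step 15
Reactants: 19 3β-acetoxy-9α,10β-dihydroxy-7-iodo-4β,5β-dimethyl-cis-decal-6-en-8-one; 20 angelic acid [(Z)-2-methylbut-2-enoic acid]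
Product: 22 3β-acetoxy-9α-angeloyloxy-10β-hydroxy-7-iodo-4β,5β-dimethyl-cis-decal-6-en-8-one, via mixed anhydride 21 (not isolated)
Conditions: 20 (3 equiv), 2,4,6-trichlorobenzoyl chloride (3 equiv), NEt3 (3 equiv), toluene, rt; then 19, 75 °C
Reagents that add atoms: 2,4,6-trichlorobenzoyl chloride, O=C(Cl)c1c(Cl)cc(Cl)cc1Cl (its atoms stay only in 21)
Why: Yamaguchi-type mixed-anhydride acylation run without a nucleophilic pyridine catalyst is the accepted way to transfer an angeloyl group with retention of Z geometry; the alcohol attacks the less hindered angeloyl carbonyl, and only the secondary C9 hydroxyl reacts because C10-OH is tertiary.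

Step 16
Reactants: 22 3β-acetoxy-9α-angeloyloxy-10β-hydroxy-7-iodo-4β,5β-dimethyl-cis-decal-6-en-8-one; 23 tributyl(1-ethoxyvinyl)stannane
Product: 25 3β-acetoxy-7-acetyl-9α-angeloyloxy-10β-hydroxy-4β,5β-dimethyl-cis-decal-6-en-8-one (target; 3S,4R,5R,9S,10R), via ethoxyvinyl dienone 24 (not isolated)
Conditions: PdCl2(PhCN)2 (5 mol%), AsPh3 (10 mol%), CuI (10 mol%), NMP, rt → 40 °C; then 1 M HCl, THF, 0 °C
Reagents that add atoms: water, O (oxygen of the acetyl group)
Why: Stille coupling of an α-iodoenone with the acetyl-anion equivalent forms C7–C(acetyl) under neutral conditions that leave both esters and the ketol alone, and brief cold acid hydrolysis of the enol ether releases the electrophilic 2-acetyl enone only in the last operation.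

Compound list
1 | 4,4-dimethoxycyclohexa-2,5-dien-1-one | COC1(OC)C=CC(=O)C=C1 | starting material
2 | (R)-4,4-dimethoxy-5-methylcyclohex-2-en-1-one | O=C1C[C@@H](C)C(OC)(OC)C=C1 | intermediate
3 | (5R,6R)-4,4-dimethoxy-5,6-dimethylcyclohex-2-en-1-one | O=C1[C@H](C)[C@@H](C)C(OC)(OC)C=C1 | intermediate
4 | allyl bromide | C=CCBr | starting material
5 | (5R,6R)-6-allyl-4,4-dimethoxy-5,6-dimethylcyclohex-2-en-1-one | C=CC[C@]1(C)[C@@H](C)C(OC)(OC)C=CC1=O | intermediate
6 | {[(5R,6R)-6-allyl-4,4-dimethoxy-5,6-dimethylcyclohex-1-en-1-yl]oxy}dimethyl(phenyl)silane | C=CC[C@]1(C)[C@@H](C)C(OC)(OC)CC=C1O[Si](C)(C)c1ccccc1 | intermediate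
7 | (2R,3R)-2-allyl-2,3-dimethylcyclohexane-1,4-dione | C=CC[C@]1(C)[C@@H](C)C(=O)CCC1=O | intermediate
8 | (2R,3R,4S)-2-allyl-4-hydroxy-2,3-dimethylcyclohexan-1-one | C=CC[C@]1(C)[C@@H](C)[C@@H](O)CCC1=O | intermediate
9 | (1S,2R,3R)-3-allyl-2,3-dimethyl-4-oxocyclohexyl acetate | C=CC[C@]1(C)[C@@H](C)[C@@H](OC(C)=O)CCC1=O | intermediate
10 | (1S,2R,3R)-2,3-dimethyl-4-oxo-3-(4-oxobutyl)cyclohexyl acetate | O=CCCC[C@]1(C)[C@@H](C)[C@@H](OC(C)=O)CCC1=O | intermediate
11 | 3β-acetoxy-10β-hydroxy-4β,5β-dimethyl-cis-decalin-9-one | O=C1CCC[C@]2(C)[C@@H](C)[C@@H](OC(C)=O)CC[C@]12O | intermediate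
12 | 3β-acetoxy-10β-hydroxy-4β,5β-dimethyl-cis-decal-7-en-9-one | O=C1C=CC[C@]2(C)[C@@H](C)[C@@H](OC(C)=O)CC[C@]12O | intermediate
13 | 3β-acetoxy-4β,5β-dimethyl-cis-decal-7-ene-9α,10β-diol | O[C@@H]1C=CC[C@]2(C)[C@@H](C)[C@@H](OC(C)=O)CC[C@]12O | intermediate
14 | 3β-acetoxy-7α,8α-epoxy-4β,5β-dimethyl-cis-decalin-9α,10β-diol | O[C@@H]1[C@@H]3O[C@@H]3C[C@]2(C)[C@@H](C)[C@@H](OC(C)=O)CC[C@]12O | intermediate
15 | 3β-acetoxy-7β-(phenylselanyl)-4β,5β-dimethyl-cis-decalin-8α,9α,10β-triol | O[C@@H]1[C@H](O)[C@@H]([Se]c3ccccc3)C[C@]2(C)[C@@H](C)[C@@H](OC(C)=O)CC[C@]12O | intermediate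
16 | Se-oxide of 15 | O[C@@H]1[C@H](O)[C@@H]([Se](=O)c3ccccc3)C[C@]2(C)[C@@H](C)[C@@H](OC(C)=O)CC[C@]12O | intermediate
17 | 3β-acetoxy-4β,5β-dimethyl-cis-decal-6-ene-8α,9α,10β-triol | O[C@@H]1[C@H](O)C=C[C@]2(C)[C@@H](C)[C@@H](OC(C)=O)CC[C@]12O | intermediate
18 | 3β-acetoxy-9α,10β-dihydroxy-4β,5β-dimethyl-cis-decal-6-en-8-one | O[C@@H]1C(=O)C=C[C@]2(C)[C@@H](C)[C@@H](OC(C)=O)CC[C@]12O | intermediate
19 | 3β-acetoxy-9α,10β-dihydroxy-7-iodo-4β,5β-dimethyl-cis-decal-6-en-8-one | O[C@@H]1C(=O)C(I)=C[C@]2(C)[C@@H](C)[C@@H](OC(C)=O)CC[C@]12O | intermediate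
20 | angelic acid, (Z)-2-methylbut-2-enoic acid | C/C=C(/C)C(=O)O | starting material
21 | (Z)-2-methylbut-2-enoic 2,4,6-trichlorobenzoic anhydride | C/C=C(/C)C(=O)OC(=O)c1c(Cl)cc(Cl)cc1Cl | intermediate
22 | 3β-acetoxy-9α-angeloyloxy-10β-hydroxy-7-iodo-4β,5β-dimethyl-cis-decal-6-en-8-one | C/C=C(/C)C(=O)O[C@@H]1C(=O)C(I)=C[C@]2(C)[C@@H](C)[C@@H](OC(C)=O)CC[C@]12O | intermediate
23 | tributyl(1-ethoxyvinyl)stannane | CCCC[Sn](CCCC)(CCCC)C(=C)OCC | starting material
24 | 3β-acetoxy-9α-angeloyloxy-7-(1-ethoxyvinyl)-10β-hydroxy-4β,5β-dimethyl-cis-decal-6-en-8-one | C/C=C(/C)C(=O)O[C@@H]1C(=O)C(C(=C)OCC)=C[C@]2(C)[C@@H](C)[C@@H](OC(C)=O)CC[C@]12O | intermediate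
25 | 3β-acetoxy-7-acetyl-9α-angeloyloxy-10β-hydroxy-4β,5β-dimethyl-cis-decal-6-en-8-one (CNP0196241.1) | C/C=C(/C)C(=O)O[C@@H]1C(=O)C(C(C)=O)=C[C@]2(C)[C@@H](C)[C@@H](OC(C)=O)CC[C@]12O | target

Total step count: 16. Longest linear sequence: 16 steps (1 → 25).

Steps most likely to fail

Step 8. Addition of the enaminol to a ketone flanked by quaternary C5 may be sluggish. Aldol cyclisation of the keto aldehyde or intermolecular homo-benzoin coupling could then take over, and attack on the wrong carbonyl face could erode the cis fusion. The fallback makes the same bond and ring by one-electron chemistry. From 10, SmI2 (THF/t-BuOH, −78 °C → rt) effects the ketyl pinacol cyclisation of the C9 aldehyde and the C10 ketone. This should give 3β-acetoxy-4β,5β-dimethyl-cis-decalin-9β,10β-diol F1, with the samarium chelate placing the two oxygens cis. Parikh–Doering oxidation (SO3·pyridine, DMSO, NEt3) of its only secondary hydroxyl comes back to 11.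

Step 12. Regioselectivity of the oxirane opening may be poor, with attack at C8 competing with C7 because C7 lies 1,3 to quaternary C5. Slow opening would also call for heating that endangers the acetate. The fallback activates the oxirane electrophilically instead of forcing a selenolate onto it. From 14, TMSOTf/2,6-lutidine (toluene, −78 °C → rt) silylates both hydroxyls and the oxirane oxygen and breaks the C7–O bond, the one remote from the electron-withdrawing C9–O substituent. DBU then removes a C6 proton in an anti-E2 step to give the 8α,9α,10β-tris(trimethylsilyl) ether of the triol F2. Citric acid in MeOH comes back to 17.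

Step 15. Acyl transfer to the hindered C9 hydroxyl may be slow. During the prolonged heating, Z→E isomerisation of the angeloyl unit and enolisation of the α-ketol, with loss of C9 configuration, can set in. The fallback attaches the ester before C8 becomes a ketone.
- From 14, the mixed anhydride 21 (toluene, 75 °C) acylates the only secondary hydroxyl to give 3β-acetoxy-9α-angeloyloxy-7α,8α-epoxy-4β,5β-dimethyl-cis-decalin-10β-ol F3. C9 cannot enolise at this stage, and the cis relation of ester and oxirane excludes participation.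
- A selenolate could add reversibly to the angelate, so the oxirane is isomerised with TMSOTf/2,6-lutidine and then DBU to the 8α,10β-bis(trimethylsilyl) ether F4.
- Citric acid in MeOH frees 3β-acetoxy-9α-angeloyloxy-4β,5β-dimethyl-cis-decal-6-ene-8α,10β-diol F5.
- MnO2 gives 3β-acetoxy-9α-angeloyloxy-10β-hydroxy-4β,5β-dimethyl-cis-decal-6-en-8-one F6.
- I2/pyridine with strict exclusion of light comes back to 22.

Further compounds
F1 | step 8 | 3β-acetoxy-4β,5β-dimethyl-cis-decalin-9β,10β-diol | O[C@H]1CCC[C@]2(C)[C@@H](C)[C@@H](OC(C)=O)CC[C@]12O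
F2 | step 12 | 3β-acetoxy-4β,5β-dimethyl-8α,9α,10β-tris(trimethylsilyloxy)-cis-decal-6-ene | C[Si](C)(C)O[C@@H]1[C@H](O[Si](C)(C)C)C=C[C@]2(C)[C@@H](C)[C@@H](OC(C)=O)CC[C@]12O[Si](C)(C)C
F3 | step 15 | 3β-acetoxy-9α-angeloyloxy-7α,8α-epoxy-4β,5β-dimethyl-cis-decalin-10β-ol | C/C=C(/C)C(=O)O[C@@H]1[C@@H]3O[C@@H]3C[C@]2(C)[C@@H](C)[C@@H](OC(C)=O)CC[C@]12O
F4 | step 15 | 3β-acetoxy-9α-angeloyloxy-4β,5β-dimethyl-8α,10β-bis(trimethylsilyloxy)-cis-decal-6-ene | C/C=C(/C)C(=O)O[C@@H]1[C@H](O[Si](C)(C)C)C=C[C@]2(C)[C@@H](C)[C@@H](OC(C)=O)CC[C@]12O[Si](C)(C)C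
F5 | step 15 | 3β-acetoxy-9α-angeloyloxy-4β,5β-dimethyl-cis-decal-6-ene-8α,10β-diol | C/C=C(/C)C(=O)O[C@@H]1[C@H](O)C=C[C@]2(C)[C@@H](C)[C@@H](OC(C)=O)CC[C@]12O
F6 | step 15 | 3β-acetoxy-9α-angeloyloxy-10β-hydroxy-4β,5β-dimethyl-cis-decal-6-en-8-one | C/C=C(/C)C(=O)O[C@@H]1C(=O)C=C[C@]2(C)[C@@H](C)[C@@H](OC(C)=O)CC[C@]12O
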